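**Plan**

1. Retrosynthesis: the two C–CH2 bonds of the methylene bridge are cut first (formaldehyde between the aromatic ring A and the trione ring B). Ring A is then cut at C1–C(=O) and C6–O in one operation, and ring B at the two C–CH3 bonds of its quaternary carbon.
2. Enabling feature: in ring A (numbered from the butanoyl-bearing C1) the neighbours C2 and C6 both carry oxygen. C1 and C6 can therefore be the two carbons of a 3-methoxyaryne (methoxy on C2, a second one on C4) that inserts into butanoic acid, with the acid oxygen ending on C6 and the acyl group on C1.
3. Forward: 3,5-dimethoxyphenol is converted into the ortho-silylaryl triflate in three steps, the aryne inserts into butanoic acid, and BCl3 frees the C2 hydroxyl. 2,4,6-Trihydroxyacetophenone is gem-dimethylated to ring B, and formaldehyde joins the two halves last. No ring is built anywhere.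
4. Stereochemistry: the target has no stereocentre and no stereogenic double bond, so none has to be set.

Key step: step 4

Remark: the target is a β-triketone drawn as one enol tautomer; the tautomers equilibrate and the drawn form is used throughout. Commercial 2,4,6-trihydroxyacetophenone monohydrate is dried before use.

**Route**

Step 1
Reactants: 1 3,5-dimethoxyphenol
Product: 2 2-bromo-3,5-dimethoxyphenol
Conditions: NBS (1.0 equiv), CH2Cl2, −78 °C → rt
Reagents that add atoms: N-bromosuccinimide, O=C1CCC(=O)N1Br
Why: Electrophilic aromatic bromination with NBS in a non-polar solvent at low temperature is directed ortho to the free hydroxyl group (hydrogen-bonded delivery of the reagent), at a carbon that is also para to a methoxy group, and one equivalent of reagent limits polybromination.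

Step 2
Reactants: 2 2-bromo-3,5-dimethoxyphenol
Product: 3 (2-bromo-3,5-dimethoxyphenoxy)trimethylsilane
Conditions: HMDS, THF, reflux; evaporation, no aqueous work-up
Reagents that add atoms: hexamethyldisilazane, C[Si](C)(C)N[Si](C)(C)C
Why: Silyl transfer from HMDS to the phenol (O-silylation) gives only volatile ammonia as co-product, so the moisture-sensitive aryl silyl ether can be taken on after evaporation.

Step 3
Reactants: 3 (2-bromo-3,5-dimethoxyphenoxy)trimethylsilane
Product: 6 3,5-dimethoxy-2-(trimethylsilyl)phenyl trifluoromethanesulfonate, via aryllithium 4 (not isolated), via lithium phenoxide 5 (not isolated)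
Conditions: n-BuLi (1.1 equiv), THF, −100 → −80 °C; then Tf2O (1.2 equiv), −100 → −80 °C; cold aq. NaHCO3
Reagents that add atoms: trifluoromethanesulfonic anhydride, O=S(=O)(OS(=O)(=O)C(F)(F)F)C(F)(F)F
Why: Bromine–lithium exchange at −100 °C gives aryllithium 4, whose carbanion takes the neighbouring silyl group from oxygen (retro-Brook 1,3 O→C silyl migration) to give phenoxide 5, and Tf2O sulfonylates that phenoxide, which is the standard way to ortho-silylaryl triflates.

Step 4
Reactants: 6 3,5-dimethoxy-2-(trimethylsilyl)phenyl trifluoromethanesulfonate (1.5 equiv); 7 butanoic acid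
Product: 9 1-(2-hydroxy-4,6-dimethoxyphenyl)butan-1-one, via 3,5-dimethoxybenzyne 8 (not isolated)
Conditions: CsF (4 equiv), THF, sealed tube, 125 °C
Reagents that add atoms: none
Why: Fluoride attacks the silicon of 6 and triflate leaves from the neighbouring carbon to give aryne 8, while the remaining CsF holds 7 as cesium butanoate. The carboxylate oxygen adds to the aryne carbon remote from the adjacent methoxy group, the aryl anion so formed attacks the ester carbonyl beside it, and the four-membered alkoxide opens to the ortho-acyl phenoxide, so the aryne is inserted into the acyl C–O bond and the aryl C–O and aryl C–C(=O) bonds are both made. The closest known reaction type is the insertion of arynes from ortho-silylaryl triflates into the C–O bond of carboxylic acids to give ortho-hydroxyaryl ketones, an intramolecular acyl transfer of the anionic Fries kind. The only ring closed is the transient four-membered one (4-exo-trig), which is not kept, and no stereocentre is formed. The step needs regioselective addition, which the inductively withdrawing methoxy group secures by distorting the aryne and stabilising negative charge on the carbon beside it, so that this carbon carries the acyl group between the two oxygens. It also needs acyl transfer to outrun protonation of the aryl anion, which the high temperature and the anhydrous carboxylate and fluoride medium should favour.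

Step 5
Reactants: 9 1-(2-hydroxy-4,6-dimethoxyphenyl)butan-1-one
Product: 10 1-(2,6-dihydroxy-4-methoxyphenyl)butan-1-one
Conditions: BCl3 (1 M in CH2Cl2, 3 equiv), CH2Cl2, −78 °C → rt; aq. HCl
Reagents that add atoms: none
Why: Chelation-controlled Lewis-acid ether cleavage, in which boron bound to the ketone oxygen reaches only the methoxy group ortho to the carbonyl, whose methyl group is removed by chloride, while the para methoxy group cannot chelate and should stay.

Step 6
Reactants: 11 2,4,6-trihydroxyacetophenone
Product: 13 2-acetyl-3,5-dihydroxy-4,4-dimethylcyclohexa-2,5-dien-1-one (acetylfilicinic acid), via 2,4,6-trihydroxy-3-methylacetophenone 12 (not isolated)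
Conditions: NaOMe (3 equiv), MeI (2.2 equiv), MeOH, 0 °C → rt; aq. HCl
Reagents that add atoms: iodomethane, CI
Why: Dearomatising C-methylation of a phloroglucinol polyanion, in which the monomethyl compound 12 can take the second methyl group at the same ring carbon to give the cross-conjugated trione as a stabilised enolate, is the established entry to acylfilicinic acids.

Step 7
Reactants: 10 1-(2,6-dihydroxy-4-methoxyphenyl)butan-1-one (slight excess); 13 acetylfilicinic acid
Product: 15 2-acetyl-6-[(3-butanoyl-2,4-dihydroxy-6-methoxyphenyl)methyl]-3,5-dihydroxy-4,4-dimethylcyclohexa-2,5-dien-1-one (CNP0378451.0), via methylidene trione 14 (not isolated)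
Conditions: 37% aq. CH2O (1.0 equiv), 1% aq. KOH, 0 °C → rt, short contact time; then dilute HCl
Reagents that add atoms: formaldehyde, C=O
Why: Base-mediated Knoevenagel–Michael sequence, in which formaldehyde condenses at the single ring CH of 13 to the enone 14 and the phenoxide of 10 adds through one of its two equivalent free ring carbons, is the classical way to methylene-bridged acylphloroglucinol dimers.

**Compound list**

1 | 3,5-dimethoxyphenol | COc1cc(O)cc(OC)c1 | starting material
2 | 2-bromo-3,5-dimethoxyphenol | COc1cc(O)c(Br)c(OC)c1 | intermediate
3 | (2-bromo-3,5-dimethoxyphenoxy)trimethylsilane | COc1cc(OC)c(Br)c(O[Si](C)(C)C)c1 | intermediate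
4 | [2,4-dimethoxy-6-(trimethylsilyloxy)phenyl]lithium (aryllithium, not isolated) | COc1cc(OC)c([Li])c(O[Si](C)(C)C)c1 | intermediate
5 | lithium 3,5-dimethoxy-2-(trimethylsilyl)phenolate (lithium phenoxide, not isolated) | [Li+].[O-]c1cc(OC)cc(OC)c1[Si](C)(C)C | intermediate
6 | 3,5-dimethoxy-2-(trimethylsilyl)phenyl trifluoromethanesulfonate | COc1cc(OC)c([Si](C)(C)C)c(OS(=O)(=O)C(F)(F)F)c1 | intermediate
7 | butanoic acid | CCCC(=O)O | starting material
8 | 3,5-dimethoxybenzyne (1,2-didehydro-3,5-dimethoxybenzene, not isolated) | COC1=CC#CC(OC)=C1 | intermediate
9 | 1-(2-hydroxy-4,6-dimethoxyphenyl)butan-1-one | CCCC(=O)c1c(O)cc(OC)cc1OC | intermediate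
10 | 1-(2,6-dihydroxy-4-methoxyphenyl)butan-1-one | CCCC(=O)c1c(O)cc(OC)cc1O | intermediate
11 | 2,4,6-trihydroxyacetophenone, 1-(2,4,6-trihydroxyphenyl)ethan-1-one | CC(=O)c1c(O)cc(O)cc1O | starting material
12 | 2,4,6-trihydroxy-3-methylacetophenone, 1-(2,4,6-trihydroxy-3-methylphenyl)ethan-1-one (not isolated) | CC(=O)c1c(O)cc(O)c(C)c1O | intermediate
13 | 2-acetyl-3,5-dihydroxy-4,4-dimethylcyclohexa-2,5-dien-1-one (acetylfilicinic acid) | CC(=O)C1=C(O)C(C)(C)C(O)=CC1=O | intermediate
14 | 2-acetyl-3-hydroxy-4,4-dimethyl-6-methylidenecyclohex-2-ene-1,5-dione (methylidene trione, not isolated) | C=C1C(=O)C(C(C)=O)=C(O)C(C)(C)C1=O | intermediate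
15 | 2-acetyl-6-[(3-butanoyl-2,4-dihydroxy-6-methoxyphenyl)methyl]-3,5-dihydroxy-4,4-dimethylcyclohexa-2,5-dien-1-one (CNP0378451.0) | CCCC(=O)c1c(O)cc(OC)c(CC2=C(O)C(C)(C)C(O)=C(C(C)=O)C2=O)c1O | target

**Count**

Total steps: 7. Longest linear sequence: 6 steps (steps 1, 2, 3, 4, 5, 7); step 6 is a one-step side branch that joins at step 7.

**Steps most likely to fail**

Step 4. The aryl anion may be protonated before the acyl group is transferred, so that the sequence stops at O-arylation, and the acyl group may be lost from the aryl ester by enolisation at the high temperature; erosion of regioselectivity is the lesser concern. The fallback gives up the aryne and uses a Lewis-acid acyl migration. It sets out from 1, which is O-acylated with butanoyl chloride (Et3N, CH2Cl2) to 3,5-dimethoxyphenyl butanoate F1. A Fries rearrangement (BF3·OEt2, 80–90 °C) should then move the acyl group to the ring carbon ortho to the oxygen, held there as the boron chelate, and the route is rejoined at 9. Material from a step 4 that stopped at O-arylation is this same ester and can be put through the same rearrangement.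

Step 7. Each partner can couple with itself through formaldehyde, bridges already formed can be exchanged in alkali, and ring A can be bridged a second time at its remaining free carbon. The fallback separates activation from coupling. It sets out from 13, which is aminomethylated with N,N-dimethylmethyleneiminium iodide in MeCN to the Mannich base 2-acetyl-6-[(dimethylamino)methyl]-3,5-dihydroxy-4,4-dimethylcyclohexa-2,5-dien-1-one F2. Warming F2 with 10 (NaOAc, dioxane, 80 °C) should release dimethylamine and generate enone 14 slowly, with only 10 present to trap it by conjugate addition, and the route is rejoined at 15.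

Step 1. Bromination at the carbon between the two methoxy groups (para to the hydroxyl) and over-bromination compete with the wanted ortho attack. The fallback installs silicon by directed ortho-metalation instead of through a bromide and sets out from 1.
- Carbamoylation with isopropyl isocyanate (cat. Et3N, CH2Cl2) gives 3,5-dimethoxyphenyl N-(propan-2-yl)carbamate F3.
- In-situ N-silylation (TMSOTf, TMEDA, Et2O), lithiation with n-BuLi/TMEDA at −78 °C at the carbon flanked by the carbamate and a methoxy group, quench with TMSCl and acidic work-up should give 3,5-dimethoxy-2-(trimethylsilyl)phenyl N-(propan-2-yl)carbamate F4.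
- DBU and Et2NH in MeCN at 40 °C cleave the carbamate, the isocyanate being trapped as the urea, and PhNTf2 added to the same pot triflates the phenoxide, which rejoins the route at 6.

**Further compounds**

F1 | step 4 | 3,5-dimethoxyphenyl butanoate | CCCC(=O)Oc1cc(OC)cc(OC)c1
F2 | step 7 | 2-acetyl-6-[(dimethylamino)methyl]-3,5-dihydroxy-4,4-dimethylcyclohexa-2,5-dien-1-one | CN(C)CC1=C(O)C(C)(C)C(O)=C(C(C)=O)C1=O
F3 | step 1 | 3,5-dimethoxyphenyl N-(propan-2-yl)carbamate | COc1cc(OC)cc(OC(=O)NC(C)C)c1
F4 | step 1 | 3,5-dimethoxy-2-(trimethylsilyl)phenyl N-(propan-2-yl)carbamate | COc1cc(OC)c([Si](C)(C)C)c(OC(=O)NC(C)C)c1
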